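Sunday's run and Tuesday's run differ in their charge of starting material, 1 M against 1.5 M, yet at 3.00 d they read 6.2 % and 5.8 % of that charge, 0.4 percentage points apart with a scatter of 0.5 points. Friday's run, with 0.90 M of partner against 1.8 M, read 2.5 % at the same time. So the percentage climbs at a pace that follows the partner, and the new flasks ask what a slower feed of that partner changes.

| flask | starting material | partner | remark | time |
|---|---|---|---|---|
| Sunday's | 1 M | 1.8 M (fed, over 0.15 h) | run made earlier; the fed solution adds 0.20 times the starting volume |  |
| Tuesday's | 1.5 M | 1.8 M (fed, over 0.15 h) | run made earlier; the fed solution adds 0.20 times the starting volume |  |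
| Friday's | 2 M | 0.90 M (fed, over 0.15 h) | run made earlier; the fed solution adds 0.20 times the starting volume |  |
| delta | 2.0 M | 1.80 M (fed, over 0.15 h) | the fed solution adds 0.20 times the starting volume | 4.0 d |
| beta | 2.0 M | 1.80 M (fed, over 0.40 h) | the fed solution adds 0.20 times the starting volume | 4.0 d |
| gamma | 2.0 M | 1.80 M (fed, over 1.2 h) | the fed solution adds 0.20 times the starting volume | 4.0 d |
| theta | 2.0 M | 1.80 M (fed, over 4.0 h) | the fed solution adds 0.20 times the starting volume | 4.0 d |
| zeta | 2.0 M | 1.80 M (fed, over 12 h) | the fed solution adds 0.20 times the starting volume | 4.0 d |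

| run | time / d | target / % |
|---|---|---|
| Sunday's | 0.500 | 1.5 |
| Sunday's | 0.833 | 0.9 |
| Sunday's | 1.25 | 2.4 |
| Sunday's | 1.67 | 3.3 |
| Sunday's | 2.50 | 5.0 |
| Sunday's | 3.00 | 6.2 |
| Tuesday's | 0.500 | 0.1 |
| Tuesday's | 0.833 | 1.1 |
| Tuesday's | 1.25 | 2.4 |
| Tuesday's | 1.67 | 2.8 |
| Tuesday's | 2.50 | 4.7 |
| Tuesday's | 3.00 | 5.8 |
| Friday's | 0.250 | 0 |
| Friday's | 0.833 | 1.1 |
| Friday's | 1.67 | 0.8 |
| Friday's | 2.50 | 0.5 |
| Friday's | 3.00 | 2.5 |

(each reading ± 0.5 percentage points)

- every charge counts on the volume at the start, and the solution that is fed holds the whole dose
- a reading or a percentage of target counts all its forms, free or not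
- "hardly changes" means that all values lie within two and a half points (for a concentration: within two and a half percent of the largest)

- amount of target at the end, in percent of the starting material charged for delta, beta, gamma, theta, zeta, in this order
- how that number moves from the first to the last of them (rises, then falls / falls, then rises / falls all the way / hardly changes / rises all the way)

Run the new flasks in slow motion, by my own reckoning. First comes the feed, 0.15 h in delta and 12 h in zeta, and even zeta's feed is shorter than the 4.0 d of the run. No earlier run has a reading inside its feed. The first readings after it, Friday's 0 % at 0.250 d and Tuesday's 0.1 % at 0.500 d, hint at an induction period, but Sunday's 1.5 % at 0.500 d does not, so the readings leave that open.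

Then comes the long middle, in which Tuesday's run climbs nearly straight. Carried straight on to 4.0 d, that climb gives 7.73 %, which is my figure for delta.

A steady feed delivers its partner, on average, at the middle of the dosing time, so a slower feed acts like a later start by that delay. Multiply zeta's delay by Tuesday's climb and you have 0.48 points. This product is the feed loss, the points of target that a run gives up at its end. Set beside the margin of 2.5 points, that makes my row one that hardly changes.

The forecast gives 7.3 %, 7.3 %, 7.25 %, 7.1 % and 6.8 %, so hardly changes, and says “The values therefore fall slightly”. Its top value stands lower than mine, but its shape is the same.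

The flasks give 6.21 %, 6.21 %, 6.20 %, 6.16 % and 6.05 %, so hardly changes.

    starting material + partner → intermediate A (k = 1.40 × 10⁻⁴ M⁻¹ min⁻¹)
    partner + intermediate A → intermediate B (k = 5.00 × 10⁻⁴ M⁻¹ min⁻¹)
    intermediate B → intermediate C (k = 6.90 × 10⁻⁴ min⁻¹)
    intermediate C ⇌ intermediate D (K = 5.80, k = 0.00380 min⁻¹)
    intermediate B → target (k = 5.70 × 10⁻⁴ min⁻¹)
    crystals ⇌ target, rate k6*(cs6 - [target]) while solid is left; crystals form when [target] > cs6 (solubility = 0.360 M, k = 0.0530 min⁻¹)
    partner + target → over-reaction product (k = 5.30 × 10⁻⁴ M⁻¹ min⁻¹)

In delta, the step of partner and intermediate A to intermediate B has half of its turnover behind it by 1.58 d, later than the end of zeta's feed, and it has 7.1 % behind it by 0.400 d. From delta to zeta the target falls by 0.16 points, a third of the feed loss of 0.48 points. On theta the feed loss is 0.16 points, and the fall from delta is 0.05 points, again a third.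

The runs are simulated with constants of no real substance.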